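**Plan**

- Retrosynthesis: the three silyl ethers come off last. The isopropenyl carbon is traced back (C=CH2, then C–CH3) to the lactol carbon of a pyran ring fused across O7/C8. That ring is cut at C1''–C2'' and O7–C(lactol), then C8–C1'' (Mannich), then O1–C2 and Cα=Cβ of the flavone (chalcone).
- Enabling feature: C8 of ring A is ortho to the free 7-OH, so O7–C7–C8–C1'' of the finished flavone can be unmasked as an o-quinone methide (C7=O, C8=CH2). The stereocentre C2'' is the carbon that attacks its CH2.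
- Forward: ring C is built by chalcone condensation and oxidative cyclisation, and the B-ring acetals are exchanged for silyl ethers. C8 is then aminomethylated and quaternised. The C6 chain is joined in the key step, which closes a temporary lactol ring onto O7. That ring is opened by methyl addition, followed by oxidation, methylenation and desilylation.
- Stereochemistry: the only stereocentre, C2'' (R), is set in the key step by the enamine of an (S)-diphenylprolinol silyl ether (Si-face attack). It is preserved by a non-basic methylenation.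

Key step: step 12

Remark: C1'' is the CH2 on C8 and C2'' the stereocentre. Lactol 18 and carbinol 19 are carried as epimer mixtures at the future isopropenyl carbon, which becomes sp2 in steps 14–15. Aminomethylation of the 7-hydroxy-5-methoxychromone is assumed to go to C8, as is usual for 7-hydroxychromones without a free 5-OH.

**Route**

Step 1
Reactants: 1 1-(2,4-dihydroxy-6-methoxyphenyl)ethanone
Product: 2 1-[4-(benzyloxy)-2-hydroxy-6-methoxyphenyl]ethanone
Conditions: BnBr (1.05 equiv), K2CO3, acetone, reflux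
Reagents that add atoms: benzyl bromide, BrCc1ccccc1
Why: Williamson etherification; the 2'-OH is held in a hydrogen bond to the acetyl carbonyl, so only the unchelated 4'-OH should be benzylated.

Step 2
Reactants: 3 2,4-dihydroxybenzaldehyde
Product: 4 2,4-bis(methoxymethoxy)benzaldehyde
Conditions: NaH, MOMCl, DMF, 0 °C → rt
Reagents that add atoms: chloromethyl methyl ether, COCCl
Why: Williamson-type double O-alkylation of the sodium phenoxides should mask both phenols, including the chelated 2-OH, as acetals that are stable to the hydroxide of the next step.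

Step 3
Reactants: 2 1-[4-(benzyloxy)-2-hydroxy-6-methoxyphenyl]ethanone; 4 2,4-bis(methoxymethoxy)benzaldehyde
Product: 5 (E)-1-[4-(benzyloxy)-2-hydroxy-6-methoxyphenyl]-3-[2,4-bis(methoxymethoxy)phenyl]prop-2-en-1-one
Conditions: KOH, EtOH–H2O, rt
Reagents that add atoms: none
Why: Claisen–Schmidt condensation; the acetophenone enolate adds to the non-enolisable aldehyde and E1cB loss of water should give the E-chalcone, with benzyl and MOM ethers inert to hydroxide.

Step 4
Reactants: 5 (E)-chalcone
Product: 7 7-(benzyloxy)-2-(2,4-dihydroxyphenyl)-5-methoxy-4H-chromen-4-one, via bis-MOM flavone 6 (not isolated)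
Conditions: I2 (10 mol%), DMSO, 130 °C; aq. Na2S2O3 wash; crude in MeOH–3 M HCl, 60 °C
Reagents that add atoms: none
Why: Iodine/DMSO oxidative cyclisation of a 2'-hydroxychalcone (6-endo oxa-Michael closure of ring C and iodine-mediated dehydrogenation, DMSO reoxidising iodide) should give the flavone, and acid methanolysis then removes both MOM acetals while the benzyl and methyl aryl ethers stay.

Step 5
Reactants: 7 7-(benzyloxy)-2-(2,4-dihydroxyphenyl)-5-methoxy-4H-chromen-4-one
Product: 8 7-(benzyloxy)-5-methoxy-2-[2,4-bis(triisopropylsilyloxy)phenyl]-4H-chromen-4-one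
Conditions: TIPSCl, imidazole, DMF, rt → 40 °C
Reagents that add atoms: chlorotriisopropylsilane, CC(C)[Si](Cl)(C(C)C)C(C)C
Why: Imidazole-promoted silylation of phenols should cap the B ring with bulky fluoride-labile groups, so that the final deprotection needs no acid, which could cyclise the 7-OH onto the isopropenyl group or ionise the tertiary alcohol.

Step 6
Reactants: 8 7-(benzyloxy)-5-methoxy-2-[2,4-bis(triisopropylsilyloxy)phenyl]-4H-chromen-4-one
Product: 9 7-hydroxy-5-methoxy-2-[2,4-bis(triisopropylsilyloxy)phenyl]-4H-chromen-4-one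
Conditions: H2 (1 atm), 10% Pd/C, EtOAc, rt
Reagents that add atoms: none
Why: Catalytic hydrogenolysis of the benzyl aryl ether should free the 7-OH without reducing the conjugated C2=C3 bond or cleaving the aryl silyl ethers in an aprotic solvent.

Step 7
Reactants: 9 7-hydroxy-5-methoxy-2-[2,4-bis(triisopropylsilyloxy)phenyl]-4H-chromen-4-one; 10 N,N-dimethylmethyleneiminium iodide
Product: 11 8-[(dimethylamino)methyl]-7-hydroxy-5-methoxy-2-[2,4-bis(triisopropylsilyloxy)phenyl]-4H-chromen-4-one
Conditions: K2CO3, CH2Cl2, rt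
Reagents that add atoms: none
Why: Mannich aminomethylation with a preformed iminium salt; the 7-phenoxide should react through C8 (ortho to O7 and para to the 5-methoxy group), and the silylated B ring does not compete.

Step 8
Reactants: 11 8-[(dimethylamino)methyl]-7-hydroxy-5-methoxy-2-[2,4-bis(triisopropylsilyloxy)phenyl]-4H-chromen-4-one
Product: 12 {7-hydroxy-5-methoxy-4-oxo-2-[2,4-bis(triisopropylsilyloxy)phenyl]-4H-chromen-8-yl}-N,N,N-trimethylmethanaminium iodide
Conditions: MeI (excess), THF, rt, dark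
Reagents that add atoms: iodomethane, CI
Why: Menshutkin quaternisation of the benzylic tertiary amine; without added base the phenol should stay unmethylated and the salt should precipitate.

Step 9
Reactants: 13 methyl hex-5-enoate
Product: 14 2-methylhept-6-en-2-ol
Conditions: MeMgBr (2.5 equiv), Et2O, 0 °C → rt; aq. NH4Cl
Reagents that add atoms: methylmagnesium bromide, C[Mg]Br
Why: Double Grignard addition to the ester should give the tertiary alcohol, the terminal alkene being inert.

Step 10
Reactants: 14 2-methylhept-6-en-2-ol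
Product: 15 triethyl[(2-methylhept-6-en-2-yl)oxy]silane
Conditions: TESOTf, 2,6-lutidine, CH2Cl2, −78 → 0 °C
Reagents that add atoms: triethylsilyl trifluoromethanesulfonate, CC[Si](CC)(CC)OS(=O)(=O)C(F)(F)F
Why: Silyl triflate/lutidine silylation is the standard way to cap a hindered tertiary alcohol, which would otherwise close onto the later aldehyde as a lactol.

Step 11
Reactants: 15 triethyl[(2-methylhept-6-en-2-yl)oxy]silane
Product: 16 5-methyl-5-(triethylsilyloxy)hexanal
Conditions: O3, CH2Cl2, −78 °C; then PPh3, → rt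
Reagents that add atoms: ozone, [O-][O+]=O
Why: Ozonolysis with reductive phosphine work-up should cleave the terminal alkene to the aldehyde without touching the silyl ether.

Step 12
Reactants: 12 {7-hydroxy-5-methoxy-4-oxo-2-[2,4-bis(triisopropylsilyloxy)phenyl]-4H-chromen-8-yl}-N,N,N-trimethylmethanaminium iodide; 16 5-methyl-5-(triethylsilyloxy)hexanal
Product: 18 (9R)-8-hydroxy-5-methoxy-9-[3-methyl-3-(triethylsilyloxy)butyl]-2-[2,4-bis(triisopropylsilyloxy)phenyl]-9,10-dihydro-4H,8H-pyrano[2,3-f]chromen-4-one as a mixture of C8 anomers, via o-quinone methide 17 (not isolated)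
Conditions: (S)-2-[diphenyl(trimethylsilyloxy)methyl]pyrrolidine (20 mol%), powdered NaHCO3 (2 equiv), 16 (2 equiv), MeCN, 0 °C → rt; crude lactol used directly
Reagents that add atoms: none
Why: Bicarbonate removes the acidic 7-OH proton and the phenoxide expels trimethylamine (E1cB), dearomatising ring A to the o-quinone methide 17 (C7=O, C8=CH2), while the catalyst condenses with 16 to its s-trans E-enamine; the enamine α-carbon adds to the exocyclic CH2, which restores aromatic ring A and forms C1''–C2'', and the phenoxide then closes onto the iminium carbon before hydrolysis frees catalyst and lactol. The closest known reaction type is the secondary-amine-catalysed enantioselective formal [4+2] (Michael addition/hemiacetalisation) of in situ generated o-quinone methides with aldehydes to chroman-2-ols. The new pyran ring closes by 6-exo-trig attack of O7 on the iminium (or aldehyde) carbon. C2'' is set by the catalyst alone: the diphenyl(silyloxy)methyl group of the (S)-pyrrolidine blocks the Re face of the enamine, so the CH2 terminus, which carries no stereochemical information, is attacked from the Si face and C2'' should come out R, while the anomeric carbon is uncontrolled and is later made planar. The step needs site selectivity, face selectivity and no racemic background path: only C8 carries the leaving group next to the 7-OH, the B-ring oxygens are silylated and the pyranone C2 is a poor acceptor, and the amine set free is tertiary and cannot form an enamine. Closure to the lactol also withdraws the aldehyde from further enamine formation, which should protect the new α-stereocentre.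

Step 13
Reactants: 18 lactol (9R)-8-hydroxy-5-methoxy-9-[3-methyl-3-(triethylsilyloxy)butyl]-2-[2,4-bis(triisopropylsilyloxy)phenyl]-9,10-dihydro-4H,8H-pyrano[2,3-f]chromen-4-one
Product: 19 7-hydroxy-8-[(2R)-2-(1-hydroxyethyl)-5-methyl-5-(triethylsilyloxy)hexyl]-5-methoxy-2-[2,4-bis(triisopropylsilyloxy)phenyl]-4H-chromen-4-one as a mixture of carbinol epimers
Conditions: MeTi(OiPr)3 (4 equiv; from ClTi(OiPr)3 + MeLi), THF, −30 °C → rt; aq. NH4Cl
Reagents that add atoms: methyltitanium triisopropoxide, C[Ti](OC(C)C)(OC(C)C)OC(C)C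
Why: Organotitanium carbonyl addition; exchange of an isopropoxide for the lactol oxygen should open the ring to the titanium phenoxide and aldehyde, which takes up methyl chemoselectively while the pyranone carbonyl and silyl ethers are left alone, and the uncontrolled carbinol centre is removed in step 14.

Step 14
Reactants: 19 7-hydroxy-8-[(2R)-2-(1-hydroxyethyl)-5-methyl-5-(triethylsilyloxy)hexyl]-5-methoxy-2-[2,4-bis(triisopropylsilyloxy)phenyl]-4H-chromen-4-one
Product: 20 8-[(2R)-2-acetyl-5-methyl-5-(triethylsilyloxy)hexyl]-7-hydroxy-5-methoxy-2-[2,4-bis(triisopropylsilyloxy)phenyl]-4H-chromen-4-one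
Conditions: Dess–Martin periodinane, NaHCO3 (buffer), CH2Cl2, 0 °C → rt
Reagents that add atoms: none
Why: Dess–Martin oxidation under buffered, non-enolising conditions should give the methyl ketone without epimerising C2'' and without oxidising the 7-OH, which is deactivated as a vinylogous acid.

Step 15
Reactants: 20 8-[(2R)-2-acetyl-5-methyl-5-(triethylsilyloxy)hexyl]-7-hydroxy-5-methoxy-2-[2,4-bis(triisopropylsilyloxy)phenyl]-4H-chromen-4-one
Product: 21 7-hydroxy-5-methoxy-8-[(2R)-5-methyl-2-(prop-1-en-2-yl)-5-(triethylsilyloxy)hexyl]-2-[2,4-bis(triisopropylsilyloxy)phenyl]-4H-chromen-4-one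
Conditions: CH2Br2, Zn, TiCl4 (preformed methylene reagent, excess), THF–CH2Cl2, 0 °C → rt
Reagents that add atoms: dibromomethane, BrCBr
Why: Lombardo–Takai methylenation; the non-basic Zn/Ti methylene reagent should convert the ketone (in equilibrium with its 7-O hemiketal) into the isopropenyl group without enolisation, so C2'' is kept, while the vinylogous-ester pyranone carbonyl and the silyl ethers are not attacked and the free phenol only consumes extra reagent.

Step 16
Reactants: 21 7-hydroxy-5-methoxy-8-[(2R)-5-methyl-2-(prop-1-en-2-yl)-5-(triethylsilyloxy)hexyl]-2-[2,4-bis(triisopropylsilyloxy)phenyl]-4H-chromen-4-one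
Product: 22 2-(2,4-dihydroxyphenyl)-7-hydroxy-8-[(2R)-5-hydroxy-5-methyl-2-(prop-1-en-2-yl)hexyl]-5-methoxy-4H-chromen-4-one
Conditions: TBAF, AcOH (1:1, excess), THF, 0 → 40 °C
Reagents that add atoms: none
Why: Fluoride-mediated desilylation should remove both aryl triisopropylsilyl ethers and the tertiary triethylsilyl ether under buffered, near-neutral conditions that cannot protonate the isopropenyl group or ionise the tertiary alcohol.

**Compound list**

1 | 1-(2,4-dihydroxy-6-methoxyphenyl)ethanone | CC(=O)c1c(O)cc(O)cc1OC | starting material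
2 | 1-[4-(benzyloxy)-2-hydroxy-6-methoxyphenyl]ethanone | CC(=O)c1c(O)cc(OCc2ccccc2)cc1OC | intermediate
3 | 2,4-dihydroxybenzaldehyde | O=Cc1ccc(O)cc1O | starting material
4 | 2,4-bis(methoxymethoxy)benzaldehyde | O=Cc1ccc(OCOC)cc1OCOC | intermediate
5 | (E)-1-[4-(benzyloxy)-2-hydroxy-6-methoxyphenyl]-3-[2,4-bis(methoxymethoxy)phenyl]prop-2-en-1-one | COc1cc(OCc2ccccc2)cc(O)c1C(=O)/C=C/c1ccc(OCOC)cc1OCOC | intermediate
6 | 7-(benzyloxy)-5-methoxy-2-[2,4-bis(methoxymethoxy)phenyl]-4H-chromen-4-one | COCOc1ccc(-c2cc(=O)c3c(OC)cc(OCc4ccccc4)cc3o2)c(OCOC)c1 | intermediate (not isolated)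
7 | 7-(benzyloxy)-2-(2,4-dihydroxyphenyl)-5-methoxy-4H-chromen-4-one | COc1cc(OCc2ccccc2)cc2oc(-c3ccc(O)cc3O)cc(=O)c12 | intermediate
8 | 7-(benzyloxy)-5-methoxy-2-[2,4-bis(triisopropylsilyloxy)phenyl]-4H-chromen-4-one | COc1cc(OCc2ccccc2)cc2oc(-c3ccc(O[Si](C(C)C)(C(C)C)C(C)C)cc3O[Si](C(C)C)(C(C)C)C(C)C)cc(=O)c12 | intermediate
9 | 7-hydroxy-5-methoxy-2-[2,4-bis(triisopropylsilyloxy)phenyl]-4H-chromen-4-one | COc1cc(O)cc2oc(-c3ccc(O[Si](C(C)C)(C(C)C)C(C)C)cc3O[Si](C(C)C)(C(C)C)C(C)C)cc(=O)c12 | intermediate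
10 | N,N-dimethylmethyleneiminium iodide | C=[N+](C)C.[I-] | starting material
11 | 8-[(dimethylamino)methyl]-7-hydroxy-5-methoxy-2-[2,4-bis(triisopropylsilyloxy)phenyl]-4H-chromen-4-one | CN(C)Cc1c(O)cc(OC)c2c(=O)cc(-c3ccc(O[Si](C(C)C)(C(C)C)C(C)C)cc3O[Si](C(C)C)(C(C)C)C(C)C)oc12 | intermediate
12 | {7-hydroxy-5-methoxy-4-oxo-2-[2,4-bis(triisopropylsilyloxy)phenyl]-4H-chromen-8-yl}-N,N,N-trimethylmethanaminium iodide | C[N+](C)(C)Cc1c(O)cc(OC)c2c(=O)cc(-c3ccc(O[Si](C(C)C)(C(C)C)C(C)C)cc3O[Si](C(C)C)(C(C)C)C(C)C)oc12.[I-] | intermediate (key-step precursor)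
13 | methyl hex-5-enoate | C=CCCCC(=O)OC | starting material
14 | 2-methylhept-6-en-2-ol | C=CCCCC(C)(C)O | intermediate
15 | triethyl[(2-methylhept-6-en-2-yl)oxy]silane | C=CCCCC(C)(C)O[Si](CC)(CC)CC | intermediate
16 | 5-methyl-5-(triethylsilyloxy)hexanal | O=CCCCC(C)(C)O[Si](CC)(CC)CC | intermediate
17 | 5-methoxy-8-methylidene-2-[2,4-bis(triisopropylsilyloxy)phenyl]-4H-chromene-4,7(8H)-dione (o-quinone methide) | C=C1C(=O)C=C(OC)C2=C1OC(-c1ccc(O[Si](C(C)C)(C(C)C)C(C)C)cc1O[Si](C(C)C)(C(C)C)C(C)C)=CC2=O | intermediate (not isolated)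
18 | (9R)-8-hydroxy-5-methoxy-9-[3-methyl-3-(triethylsilyloxy)butyl]-2-[2,4-bis(triisopropylsilyloxy)phenyl]-9,10-dihydro-4H,8H-pyrano[2,3-f]chromen-4-one (C8 anomers) | OC1[C@H](CCC(C)(C)O[Si](CC)(CC)CC)Cc2c(O1)cc(OC)c3c(=O)cc(-c4ccc(O[Si](C(C)C)(C(C)C)C(C)C)cc4O[Si](C(C)C)(C(C)C)C(C)C)oc23 | intermediate (key-step product)
19 | 7-hydroxy-8-[(2R)-2-(1-hydroxyethyl)-5-methyl-5-(triethylsilyloxy)hexyl]-5-methoxy-2-[2,4-bis(triisopropylsilyloxy)phenyl]-4H-chromen-4-one (carbinol epimers) | CC(O)[C@H](CCC(C)(C)O[Si](CC)(CC)CC)Cc1c(O)cc(OC)c2c(=O)cc(-c3ccc(O[Si](C(C)C)(C(C)C)C(C)C)cc3O[Si](C(C)C)(C(C)C)C(C)C)oc12 | intermediate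
20 | 8-[(2R)-2-acetyl-5-methyl-5-(triethylsilyloxy)hexyl]-7-hydroxy-5-methoxy-2-[2,4-bis(triisopropylsilyloxy)phenyl]-4H-chromen-4-one | CC(=O)[C@H](CCC(C)(C)O[Si](CC)(CC)CC)Cc1c(O)cc(OC)c2c(=O)cc(-c3ccc(O[Si](C(C)C)(C(C)C)C(C)C)cc3O[Si](C(C)C)(C(C)C)C(C)C)oc12 | intermediate
21 | 7-hydroxy-5-methoxy-8-[(2R)-5-methyl-2-(prop-1-en-2-yl)-5-(triethylsilyloxy)hexyl]-2-[2,4-bis(triisopropylsilyloxy)phenyl]-4H-chromen-4-one | C=C(C)[C@H](CCC(C)(C)O[Si](CC)(CC)CC)Cc1c(O)cc(OC)c2c(=O)cc(-c3ccc(O[Si](C(C)C)(C(C)C)C(C)C)cc3O[Si](C(C)C)(C(C)C)C(C)C)oc12 | intermediate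
22 | 2-(2,4-dihydroxyphenyl)-7-hydroxy-8-[(2R)-5-hydroxy-5-methyl-2-(prop-1-en-2-yl)hexyl]-5-methoxy-4H-chromen-4-one | C=C(C)[C@H](CCC(C)(C)O)Cc1c(O)cc(OC)c2c(=O)cc(-c3ccc(O)cc3O)oc12 | target

**Step count and risks**

Total: 16 steps. Longest linear sequence: 12 steps (steps 1, 3–8, 12–16).

Steps most likely to fail:

Step 12. The 7-phenoxide is a weak donor, so loss of trimethylamine may be slower than self-aldolisation of the aldehyde and N-alkylation of the catalyst by the quinone methide. Enantiopurity may also erode if the lactol opens and re-forms the enamine. The fallback forms the same C1''–C2'' bond under auxiliary control, setting out from 16 and 12 and returning at 18. Aldehyde 16 would be oxidised (Pinnick oxidation) to 5-methyl-5-(triethylsilyloxy)hexanoic acid F1. This is N-acylated (PivCl, Et3N, then LiCl and (S)-4-benzyl-1,3-oxazolidin-2-one) to (4S)-4-benzyl-3-[5-methyl-5-(triethylsilyloxy)hexanoyl]-1,3-oxazolidin-2-one F2. Its sodium Z-enolate (NaHMDS, THF, −78 °C) is combined with salt 12 that has been deprotonated with one equivalent of NaHMDS. On warming to about −30 °C the quinone methide 17 is released and should be taken up on the enolate face opposite the benzyl group (Evans alkylation in its Michael variant), giving (4S)-4-benzyl-3-[(2R)-2-({7-hydroxy-5-methoxy-4-oxo-2-[2,4-bis(triisopropylsilyloxy)phenyl]-4H-chromen-8-yl}methyl)-5-methyl-5-(triethylsilyloxy)hexanoyl]-1,3-oxazolidin-2-one F3. Et3N/DMAP should let the 7-OH close onto the imide carbonyl with loss of the oxazolidinone, giving (9R)-5-methoxy-9-[3-methyl-3-(triethylsilyloxy)butyl]-2-[2,4-bis(triisopropylsilyloxy)phenyl]-9,10-dihydro-4H,8H-pyrano[2,3-f]chromene-4,8-dione F4. DIBAL-H (CH2Cl2, −78 °C) reduces this lactone to lactol 18.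

Step 13. The titanium lactolate may fail to open, or methyl transfer may be slower than loss of the reagent at the Lewis-basic pyranone oxygen, so that lactol is returned. The fallback sets out from 18 and returns at 20, bypassing 19 and step 14. Lactol 18 is methylenated through its open aldehyde form with methylenetriphenylphosphorane (Wittig reaction; Ph3PCH3Br, NaHMDS, THF, 0 °C) to 8-[(2R)-2-ethenyl-5-methyl-5-(triethylsilyloxy)hexyl]-7-hydroxy-5-methoxy-2-[2,4-bis(triisopropylsilyloxy)phenyl]-4H-chromen-4-one F5. Wacker–Tsuji oxidation of this monosubstituted alkene (PdCl2 cat., CuCl, O2, DMF–H2O) should give methyl ketone 20.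

Step 15. The ketone may rest as its cyclic hemiketal with the 7-OH, and the phenol may quench the methylene reagent, so conversion may stall. Long exposure to the Lewis-acidic mixture may also strip the tertiary silyl ether. The fallback is a stepwise Peterson olefination, setting out from 20 and returning at 21. Ketone 20 is treated with (trimethylsilyl)methylcerium dichloride (TMSCH2Li, CeCl3, THF, −78 °C), which adds without enolisation, to give 7-hydroxy-8-[(2R)-2-[2-hydroxy-1-(trimethylsilyl)propan-2-yl]-5-methyl-5-(triethylsilyloxy)hexyl]-5-methoxy-2-[2,4-bis(triisopropylsilyloxy)phenyl]-4H-chromen-4-one F6. KHMDS in THF (syn-elimination of the β-silyl alkoxide) should then give alkene 21.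

Further compounds
F1 | step 12 | 5-methyl-5-(triethylsilyloxy)hexanoic acid | CC[Si](CC)(CC)OC(C)(C)CCCC(=O)O
F2 | step 12 | (4S)-4-benzyl-3-[5-methyl-5-(triethylsilyloxy)hexanoyl]-1,3-oxazolidin-2-one | CC[Si](CC)(CC)OC(C)(C)CCCC(=O)N1[C@@H](Cc2ccccc2)COC1=O
F3 | step 12 | (4S)-4-benzyl-3-[(2R)-2-({7-hydroxy-5-methoxy-4-oxo-2-[2,4-bis(triisopropylsilyloxy)phenyl]-4H-chromen-8-yl}methyl)-5-methyl-5-(triethylsilyloxy)hexanoyl]-1,3-oxazolidin-2-one | O=C([C@H](CCC(C)(C)O[Si](CC)(CC)CC)Cc1c(O)cc(OC)c2c(=O)cc(-c3ccc(O[Si](C(C)C)(C(C)C)C(C)C)cc3O[Si](C(C)C)(C(C)C)C(C)C)oc12)N1[C@@H](Cc2ccccc2)COC1=O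
F4 | step 12 | (9R)-5-methoxy-9-[3-methyl-3-(triethylsilyloxy)butyl]-2-[2,4-bis(triisopropylsilyloxy)phenyl]-9,10-dihydro-4H,8H-pyrano[2,3-f]chromene-4,8-dione | O=C1[C@H](CCC(C)(C)O[Si](CC)(CC)CC)Cc2c(O1)cc(OC)c3c(=O)cc(-c4ccc(O[Si](C(C)C)(C(C)C)C(C)C)cc4O[Si](C(C)C)(C(C)C)C(C)C)oc23
F5 | step 13 | 8-[(2R)-2-ethenyl-5-methyl-5-(triethylsilyloxy)hexyl]-7-hydroxy-5-methoxy-2-[2,4-bis(triisopropylsilyloxy)phenyl]-4H-chromen-4-one | C=C[C@H](CCC(C)(C)O[Si](CC)(CC)CC)Cc1c(O)cc(OC)c2c(=O)cc(-c3ccc(O[Si](C(C)C)(C(C)C)C(C)C)cc3O[Si](C(C)C)(C(C)C)C(C)C)oc12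
F6 | step 15 | 7-hydroxy-8-[(2R)-2-[2-hydroxy-1-(trimethylsilyl)propan-2-yl]-5-methyl-5-(triethylsilyloxy)hexyl]-5-methoxy-2-[2,4-bis(triisopropylsilyloxy)phenyl]-4H-chromen-4-one (carbinol epimers) | C[Si](C)(C)CC(C)(O)[C@H](CCC(C)(C)O[Si](CC)(CC)CC)Cc1c(O)cc(OC)c2c(=O)cc(-c3ccc(O[Si](C(C)C)(C(C)C)C(C)C)cc3O[Si](C(C)C)(C(C)C)C(C)C)oc12
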